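(The runs were computed on assumed constants.)

Two questions stand before us: how much X each flask of the row holds at the end, and how the row runs.

in all of them: Z 0.050 M
- blue: D 0.47 equiv; run made earlier
- teal: D 2 equiv; run made earlier
- north: D 0.600 equiv; time 40 h
- south-west: D 1.00 equiv; time 40 h
- west: D 1.50 equiv; time 40 h
- south-east: D 2.50 equiv; time 40 h
- south: D 3.00 equiv; time 40 h

- blue (time / h: X / %): 4.00: 27; 10.0: 36; 20.0: 38; 30.0: 38
- teal (time / h: X / %): 8.00: 42; 15.0: 46; 20.0: 45; 30.0: 44

(readings scatter by 2 percentage points)

* amount of X at the end, in percent of the Z charged for north, south-west, west, south-east, south, in this order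
* how the row runs (hardly changes / rises, then falls / falls, then rises / falls all the way / rises all the way)

- "hardly changes" means that all values lie within two and a half points (for a concentration: within two and a half percent of the largest)

We keep a ledger of D, the limiting reagent in blue, whose charge of 0.47 equiv lies below one equivalent.

Step 1. X is the peak we can read. In blue it stands at 38% after 30.0 h, a reading with a scatter of 2 percentage points.

Step 2. We divide that reading by the charge of D. This gives the capture, the share of the D charged that stands as X at the end: 80.9% in blue.

Step 3. The books of blue close with a second entry: 19.1% of its D is unspent or stands in forms we do not read.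

Step 4. Teal is charged with 2 equiv, so Z is the smaller charge there. Its capture is 22.5%, lower than blue's, so we carry the capture to charges below one equivalent.

Step 5. North lies below one equivalent, and our reckoning puts its X at 48.5%. The same product for south-west is 80.9%. Since teal reads 45%, we expect the row to rise, then fall.

Step 6. The forecast differs from our reckoning: it gives 46%, 59%, 56%, 34% and 27%, with the shape rises, then falls. It starts from this: “Both plateaus are flat, so these look like equilibria.”

Step 7. The flasks give 48.3%, 67.9%, 60.1%, 34.4% and 27.3%, and the shape is rises, then falls.

    Z + D → X (k = 7.40 /M/h)
    D + X ⇌ E (K = 36.0 /M, k = 10.0 /M/h)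
    X → J (k = 0.00570 /h)

North's capture is 80.5%, beside blue's 80.9%, and south-west's is 67.9%. North holds 48.3% of X after 40.0 h in part because E gives back D and X, and in part because the reading is taken at that hour. Without the undoing of E, north holds 24.0% of X at that hour. With the undoing in place, north holds 6.46% of X after 400 h.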